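**Strategy.** The route rests on disconnecting the C3–C4 bond of pyran ring C of the upper catechin unit. C3 (the carbinol carbon) and C4 (the benzylic carbon that carries the interflavan bond to C8 of ring D of the lower unit) are adjacent sp3 carbons, which is the retron of a C3=C4 olefin. Ring-closing metathesis of an enantioenriched 1-arylallyl 2-vinylaryl ether forges this bond and closes ring C as a flav-3-ene in one operation. The olefin then delivers the C3 hydroxyl by syn-dihydroxylation anti to the C2 aryl group and, through ionisation of the benzylic C4 hydroxyl, the interflavan bond to benzylated EGCG.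

Key step: step 7

Remark: the target is read as catechin-(4α→8)-epigallocatechin 3-O-gallate, upper unit (2R,3S,4S), lower unit (2R,3R); compounds 1, 5, 14 and 16 and all reagents are taken as commercial.
Remark: the sense of induction in step 6 is assigned by analogy with the parent cinnamyl carbonate; the mirror-image ligand is used if it proves to be the opposite.

**Step 1**
Reactants: 1 3,4-bis(benzyloxy)benzaldehyde
Product: 2 ethyl (E)-3-[3,4-bis(benzyloxy)phenyl]prop-2-enoate
Conditions: Ph3P=CHCO2Et (1.2 equiv), toluene, 90 °C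
Reagents that add atoms: ethyl (triphenylphosphoranylidene)acetate, CCOC(=O)C=P(c1ccccc1)(c1ccccc1)c1ccccc1
Why: Wittig olefination with a stabilised ylide should convert the unhindered aryl aldehyde into the (E)-enoate, and no stereocentre is formed.

**Step 2**
Reactants: 2 ethyl (E)-3-[3,4-bis(benzyloxy)phenyl]prop-2-enoate
Product: 3 (E)-3-[3,4-bis(benzyloxy)phenyl]prop-2-en-1-ol
Conditions: iBu2AlH (diisobutylaluminium hydride, 2.2 equiv), CH2Cl2, −78 °C; aqueous potassium sodium tartrate
Reagents that add atoms: none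
Why: Low-temperature DIBAL-H reduction of an α,β-unsaturated ester proceeds by two 1,2-hydride deliveries to the allylic alcohol without touching the olefin or the benzyl ethers.

**Step 3**
Reactants: 3 (E)-3-[3,4-bis(benzyloxy)phenyl]prop-2-en-1-ol
Product: 4 (E)-3-[3,4-bis(benzyloxy)phenyl]prop-2-en-1-yl methyl carbonate
Conditions: ClCO2Me (1.3 equiv), pyridine, CH2Cl2, 0 °C
Reagents that add atoms: methyl chloroformate, COC(=O)Cl
Why: Acylation of the primary allylic alcohol with a chloroformate (carbonate formation) should give the linear allylic carbonate that iridium-catalysed allylic substitution requires.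

**Step 4**
Reactants: 5 3,5-bis(benzyloxy)phenol
Product: 7 4,6-bis(benzyloxy)-2-hydroxybenzaldehyde, via 3,5-bis(benzyloxy)-2-(hydroxymethyl)phenol 6 (not isolated)
Conditions: MgCl2 (1.5 equiv), Et3N (3.75 equiv), paraformaldehyde (6 equiv), MeCN, reflux; 1 M HCl work-up
Reagents that add atoms: paraformaldehyde (reacting as formaldehyde), C=O
Why: Casnati–Skattebøl ortho-formylation: the magnesium phenoxide delivers formaldehyde to the ortho carbon (the two ortho positions of 5 are equivalent) and the salicyl alcohol 6 is oxidised in the flask by a second formaldehyde through an Oppenauer-type hydride transfer, so that no attack between the two benzyloxy groups is expected.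

**Step 5**
Reactants: 7 4,6-bis(benzyloxy)-2-hydroxybenzaldehyde
Product: 9 3,5-bis(benzyloxy)-2-vinylphenol, via potassium 3,5-bis(benzyloxy)-2-formylphenoxide 8 (not isolated)
Conditions: Ph3PCH3Br (2.6 equiv), KOtBu (2.5 equiv), THF, 0 °C to 50 °C; aqueous NH4Cl
Reagents that add atoms: methyltriphenylphosphonium bromide, C[P+](c1ccccc1)(c1ccccc1)c1ccccc1.[Br-]
Why: Wittig methylenation with excess non-stabilised ylide should convert the formyl group into the vinyl group although the substrate reacts as its phenoxide 8, as in the known preparation of 2-vinylphenols from salicylaldehydes.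

**Step 6**
Reactants: 9 3,5-bis(benzyloxy)-2-vinylphenol, 4 (E)-3-[3,4-bis(benzyloxy)phenyl]prop-2-en-1-yl methyl carbonate
Product: 11 (S)-1-[3,4-bis(benzyloxy)phenyl]prop-2-en-1-yl 3,5-bis(benzyloxy)-2-vinylphenyl ether, via lithium 3,5-bis(benzyloxy)-2-vinylphenoxide 10 (not isolated)
Conditions: LiN(SiMe3)2 (1.0 equiv on 9), THF, 0 °C; then 4 (0.75 equiv), [Ir(cod)Cl]2 (2 mol %), (Sa,Sc,Sc)-O,O'-(1,1'-binaphthalene-2,2'-diyl) N,N-bis(1-phenylethyl)phosphoramidite (4 mol %), THF, 50 °C
Reagents that add atoms: none
Why: Iridium-catalysed asymmetric allylic etherification of a linear cinnamyl-type carbonate with an alkali aryloxide: the cyclometallated iridium phosphoramidite forms an allyl complex that the aryloxide attacks at the aryl-substituted terminus, which should give the branched ether and set the future C2 stereocentre (S) under catalyst control.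

**Step 7**
Reactants: 11 (S)-1-[3,4-bis(benzyloxy)phenyl]prop-2-en-1-yl 3,5-bis(benzyloxy)-2-vinylphenyl ether
Product: 12 (S)-5,7-bis(benzyloxy)-2-[3,4-bis(benzyloxy)phenyl]-2H-chromene
Conditions: second-generation Grubbs catalyst RuCl2(=CHPh)(PCy3)(H2IMes) (5 mol %), degassed CH2Cl2 (0.01 M), 40 °C, dark
Reagents that add atoms: none
Why: Ring-closing olefin metathesis: the ruthenium benzylidene initiates on one terminal olefin of 11, the resulting alkylidene engages the second olefin in an intramolecular [2+2] cycloaddition, and cycloreversion of the ruthenacyclobutane forms the C3=C4 bond and expels ethylene, whose loss drives the reaction. The closest known reaction type is the metathesis of 2-(allyloxy)styrenes to 2H-chromenes. Ring C is closed as a six-membered oxacycle from a 1,7-diene whose two olefins are held ortho to each other on ring A, so the cis ring olefin is the only possible geometry. No new stereocentre is formed; the C2 stereocentre set in step 6 lies outside the reacting carbons and should be carried through unchanged because the conditions are neutral and non-ionising. The step needs ring closure over cross-metathesis and no ruthenium hydride isomerisation of the allylic ether, which high dilution, two monosubstituted olefins and a short reaction time (with 1,4-benzoquinone as hydride scavenger if needed) should secure. The new C3=C4 olefin is the handle from which C3 and C4 of the target are set in steps 8 and 11.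

**Step 8**
Reactants: 12 (S)-5,7-bis(benzyloxy)-2-[3,4-bis(benzyloxy)phenyl]-2H-chromene
Product: 13 (2R,3S,4S)-5,7-bis(benzyloxy)-2-[3,4-bis(benzyloxy)phenyl]chromane-3,4-diol (2,3-trans-3,4-cis)
Conditions: OsO4 (2 mol %), NMO (1.5 equiv), acetone/H2O 8:1, 0 °C to rt; aqueous Na2SO3
Reagents that add atoms: osmium tetroxide (catalytic oxygen carrier), O=[Os](=O)(=O)=O; N-methylmorpholine N-oxide, C[N+]1([O-])CCOCC1; water, O
Why: Upjohn syn-dihydroxylation: the addition should occur on the face of the C3=C4 olefin opposite the C2 aryl group, which sets C3 (S, hydroxyl trans to the aryl group) and C4 (S, hydroxyl cis to the C3 hydroxyl) by substrate control, as known for flav-3-enes.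

**Step 9**
Reactants: 14 (−)-epigallocatechin
Product: 15 5,7,3',4',5'-penta-O-benzyl-(−)-epigallocatechin
Conditions: BnBr (5.5 equiv), K2CO3 (6 equiv), DMF, −10 °C to rt, argon, dark
Reagents that add atoms: benzyl bromide, BrCc1ccccc1
Why: Williamson etherification: the carbonate base deprotonates only the five phenols, so the secondary C3 hydroxyl should stay free, and low temperature with exclusion of oxygen should outpace base-induced epimerisation at C2 and oxidation of the pyrogallol ring; no stereocentre is touched.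

**Step 10**
Reactants: 15 5,7,3',4',5'-penta-O-benzyl-(−)-epigallocatechin, 16 3,4,5-tris(benzyloxy)benzoic acid
Product: 17 octa-O-benzyl-(−)-epigallocatechin 3-O-gallate
Conditions: DCC (1.5 equiv), DMAP (0.3 equiv), CH2Cl2, 0 °C to rt
Reagents that add atoms: none
Why: Steglich esterification: DMAP transfers the acyl group from the O-acylisourea of 16 to the axial C3 hydroxyl of 15, and because the bond is formed at oxygen the C3 configuration is retained.

**Step 11**
Reactants: 13 (2R,3S,4S)-5,7-bis(benzyloxy)-2-[3,4-bis(benzyloxy)phenyl]chromane-3,4-diol, 17 octa-O-benzyl-(−)-epigallocatechin 3-O-gallate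
Product: 18 dodeca-O-benzyl catechin-(4α→8)-epigallocatechin 3-O-gallate (upper 3-OH free)
Conditions: 17 (4 equiv), TMSOTf (0.2 equiv), 4 Å molecular sieves, CH2Cl2, −78 °C to −40 °C; Et3N quench; excess 17 recovered
Reagents that add atoms: none
Why: Lewis-acid-promoted Friedel–Crafts-type flavan-4-yl coupling: TMSOTf ionises the benzylic C4 hydroxyl of 13 (cation stabilised by the ortho and para oxygens of ring A), and C8 of ring D of 17, the most nucleophilic arene carbon, should attack the face opposite the C3 oxygen substituent to set C4 (S) in the 3,4-trans, all-equatorial arrangement, excess 17 suppressing oligomerisation.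

**Step 12**
Reactants: 18 dodeca-O-benzyl catechin-(4α→8)-epigallocatechin 3-O-gallate
Product: 19 catechin-(4α→8)-epigallocatechin 3-O-gallate (target)
Conditions: H2 (1 atm), Pd(OH)2/C (20 wt %), THF/MeOH/H2O 20:1:1, rt; filtration under argon, lyophilisation
Reagents that add atoms: none
Why: Catalytic hydrogenolysis of the twelve benzyl ethers over palladium hydroxide on carbon under neutral conditions should leave the galloyl ester, the interflavan C4–C8 bond and all five stereocentres untouched.

**Compound list**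

1 | 3,4-bis(benzyloxy)benzaldehyde | O=Cc1ccc(OCc2ccccc2)c(OCc2ccccc2)c1 | starting material
2 | ethyl (E)-3-[3,4-bis(benzyloxy)phenyl]prop-2-enoate | CCOC(=O)/C=C/c1ccc(OCc2ccccc2)c(OCc2ccccc2)c1 | intermediate
3 | (E)-3-[3,4-bis(benzyloxy)phenyl]prop-2-en-1-ol | OC/C=C/c1ccc(OCc2ccccc2)c(OCc2ccccc2)c1 | intermediate
4 | (E)-3-[3,4-bis(benzyloxy)phenyl]prop-2-en-1-yl methyl carbonate | COC(=O)OC/C=C/c1ccc(OCc2ccccc2)c(OCc2ccccc2)c1 | intermediate
5 | 3,5-bis(benzyloxy)phenol | Oc1cc(OCc2ccccc2)cc(OCc2ccccc2)c1 | starting material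
6 | 3,5-bis(benzyloxy)-2-(hydroxymethyl)phenol | OCc1c(O)cc(OCc2ccccc2)cc1OCc1ccccc1 | intermediate (not isolated)
7 | 4,6-bis(benzyloxy)-2-hydroxybenzaldehyde | O=Cc1c(O)cc(OCc2ccccc2)cc1OCc1ccccc1 | intermediate
8 | potassium 3,5-bis(benzyloxy)-2-formylphenoxide | O=Cc1c([O-])cc(OCc2ccccc2)cc1OCc1ccccc1.[K+] | intermediate (not isolated)
9 | 3,5-bis(benzyloxy)-2-vinylphenol | C=Cc1c(O)cc(OCc2ccccc2)cc1OCc1ccccc1 | intermediate
10 | lithium 3,5-bis(benzyloxy)-2-vinylphenoxide | C=Cc1c([O-])cc(OCc2ccccc2)cc1OCc1ccccc1.[Li+] | intermediate (not isolated)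
11 | (S)-1-[3,4-bis(benzyloxy)phenyl]prop-2-en-1-yl 3,5-bis(benzyloxy)-2-vinylphenyl ether | C=C[C@H](Oc1cc(OCc2ccccc2)cc(OCc2ccccc2)c1C=C)c1ccc(OCc2ccccc2)c(OCc2ccccc2)c1 | intermediate
12 | (S)-5,7-bis(benzyloxy)-2-[3,4-bis(benzyloxy)phenyl]-2H-chromene | C1=C[C@@H](c2ccc(OCc3ccccc3)c(OCc3ccccc3)c2)Oc2cc(OCc3ccccc3)cc(OCc3ccccc3)c21 | intermediate
13 | (2R,3S,4S)-5,7-bis(benzyloxy)-2-[3,4-bis(benzyloxy)phenyl]chromane-3,4-diol | O[C@H]1c2c(OCc3ccccc3)cc(OCc3ccccc3)cc2O[C@H](c2ccc(OCc3ccccc3)c(OCc3ccccc3)c2)[C@H]1O | intermediate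
14 | (−)-epigallocatechin, (2R,3R) | O[C@@H]1Cc2c(O)cc(O)cc2O[C@@H]1c1cc(O)c(O)c(O)c1 | starting material
15 | 5,7,3',4',5'-penta-O-benzyl-(−)-epigallocatechin, (2R,3R) | O[C@@H]1Cc2c(OCc3ccccc3)cc(OCc3ccccc3)cc2O[C@@H]1c1cc(OCc2ccccc2)c(OCc2ccccc2)c(OCc2ccccc2)c1 | intermediate
16 | 3,4,5-tris(benzyloxy)benzoic acid | O=C(O)c1cc(OCc2ccccc2)c(OCc2ccccc2)c(OCc2ccccc2)c1 | starting material
17 | octa-O-benzyl-(−)-epigallocatechin 3-O-gallate | O=C(O[C@@H]1Cc2c(OCc3ccccc3)cc(OCc3ccccc3)cc2O[C@@H]1c1cc(OCc2ccccc2)c(OCc2ccccc2)c(OCc2ccccc2)c1)c1cc(OCc2ccccc2)c(OCc2ccccc2)c(OCc2ccccc2)c1 | intermediate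
18 | dodeca-O-benzyl catechin-(4α→8)-epigallocatechin 3-O-gallate, upper unit (2R,3S,4S), lower unit (2R,3R) | O=C(O[C@@H]1Cc2c(OCc3ccccc3)cc(OCc3ccccc3)c([C@@H]3c4c(OCc5ccccc5)cc(OCc5ccccc5)cc4O[C@H](c4ccc(OCc5ccccc5)c(OCc5ccccc5)c4)[C@H]3O)c2O[C@@H]1c1cc(OCc2ccccc2)c(OCc2ccccc2)c(OCc2ccccc2)c1)c1cc(OCc2ccccc2)c(OCc2ccccc2)c(OCc2ccccc2)c1 | intermediate
19 | catechin-(4α→8)-epigallocatechin 3-O-gallate (CNP0246304.1) | O=C(O[C@@H]1Cc2c(O)cc(O)c([C@@H]3c4c(O)cc(O)cc4O[C@H](c4ccc(O)c(O)c4)[C@H]3O)c2O[C@@H]1c1cc(O)c(O)c(O)c1)c1cc(O)c(O)c(O)c1 | target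

**Step count.** Total: 12 steps. Longest linear sequence: 8 steps (steps 1, 2, 3, 6, 7, 8, 11, 12).

**Steps most likely to fail**

1. Step 11 (interflavan coupling). What may go wrong: attack of ring D on the face of the C4 cation cis to the C3 oxygen, attack through C6 instead of C8, self-condensation of 13 or further alkylation of 18, and loss of the C3 proton from the cation. The fallback replaces simple substrate control by neighbouring-group control. It sets out from 13, which is acylated on both hydroxyls (levulinic acid, DCC, DMAP, CH2Cl2) to the 3,4-bis(4-oxopentanoate) of diol 13 F1, with the configuration of 13 retained. With TMSOTf and 17 in CH2Cl2 at −78 °C the benzylic C4 ester leaves and the C3 ester carbonyl bridges the cation on the face of the C3 oxygen, so ring D can only attack from the opposite face; this should give the upper 3-O-levulinoyl derivative of 18 F2. Hydrazine acetate in CH2Cl2/MeOH removes the levulinoyl group without touching the galloyl ester, and the route is rejoined at 18.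

2. Step 6 (allylic etherification). What may go wrong: C-allylation of the ambident, electron-rich phenoxide, attack at the unsubstituted allyl terminus, and re-ionisation of the electron-rich branched ether with loss of enantiopurity. The fallback forms the C2–O bond by inversion of a preformed carbinol stereocentre. It sets out from 1, which with vinylmagnesium bromide (THF, −78 °C) gives racemic 1-[3,4-bis(benzyloxy)phenyl]prop-2-en-1-ol F3. Kinetic resolution with Candida antarctica lipase B and vinyl acetate (hexane, rt), following the usual enantiopreference of this lipase for aryl carbinols, should give (R)-1-[3,4-bis(benzyloxy)phenyl]prop-2-en-1-yl acetate F4, separated from the unreacted (S)-enantiomer of F3. Methanolysis (K2CO3, MeOH) gives (R)-1-[3,4-bis(benzyloxy)phenyl]prop-2-en-1-ol F5, and a Mitsunobu reaction with 9 (PPh3, DIAD, toluene, −20 °C) with inversion rejoins the route at 11.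

3. Step 8 (dihydroxylation). What may go wrong: addition on the face syn to the C2 aryl group, over-oxidation of the electron-rich benzylic diol to the ketol, and ionisation of the C4 hydroxyl of 13 during isolation. The fallback replaces the diol by a 4-alkoxy electrophile made through epoxidation. It sets out from 12: dimethyldioxirane (acetone/CH2Cl2, −40 °C, dark) should epoxidise the C3=C4 olefin on the face anti to the C2 aryl group to give (2R)-5,7-bis(benzyloxy)-2-[3,4-bis(benzyloxy)phenyl]-3,4-epoxychromane F6, which is not isolated. Methanol added to the cold solution opens the epoxide at the benzylic C4 carbon, mainly with inversion, to (2R,3S,4R)-5,7-bis(benzyloxy)-2-[3,4-bis(benzyloxy)phenyl]-4-methoxychroman-3-ol F7. Under the conditions of step 11 (TMSOTf, 17, CH2Cl2, −78 °C) this ether loses methanol to the same C4 cation as 13, so its C4 configuration is of no consequence, and the route is rejoined at 18.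

**Further compounds**

F1 | step 11 | 3,4-bis(4-oxopentanoate) of diol 13 (configuration of 13 retained) | CC(=O)CCC(=O)O[C@H]1c2c(OCc3ccccc3)cc(OCc3ccccc3)cc2O[C@H](c2ccc(OCc3ccccc3)c(OCc3ccccc3)c2)[C@H]1OC(=O)CCC(C)=O
F2 | step 11 | upper 3-O-levulinoyl derivative of 18 | O=C(O[C@@H]1Cc2c(OCc3ccccc3)cc(OCc3ccccc3)c([C@@H]3c4c(OCc5ccccc5)cc(OCc5ccccc5)cc4O[C@H](c4ccc(OCc5ccccc5)c(OCc5ccccc5)c4)[C@H]3OC(=O)CCC(C)=O)c2O[C@@H]1c1cc(OCc2ccccc2)c(OCc2ccccc2)c(OCc2ccccc2)c1)c1cc(OCc2ccccc2)c(OCc2ccccc2)c(OCc2ccccc2)c1
F3 | step 6 | racemic 1-[3,4-bis(benzyloxy)phenyl]prop-2-en-1-ol | C=CC(O)c1ccc(OCc2ccccc2)c(OCc2ccccc2)c1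
F4 | step 6 | (R)-1-[3,4-bis(benzyloxy)phenyl]prop-2-en-1-yl acetate | C=C[C@@H](OC(C)=O)c1ccc(OCc2ccccc2)c(OCc2ccccc2)c1
F5 | step 6 | (R)-1-[3,4-bis(benzyloxy)phenyl]prop-2-en-1-ol | C=C[C@@H](O)c1ccc(OCc2ccccc2)c(OCc2ccccc2)c1
F6 | step 8 | (2R)-5,7-bis(benzyloxy)-2-[3,4-bis(benzyloxy)phenyl]-3,4-epoxychromane, epoxide anti to the C2 aryl group | O1[C@H]2c3c(OCc4ccccc4)cc(OCc4ccccc4)cc3O[C@H](c3ccc(OCc4ccccc4)c(OCc4ccccc4)c3)[C@H]21
F7 | step 8 | (2R,3S,4R)-5,7-bis(benzyloxy)-2-[3,4-bis(benzyloxy)phenyl]-4-methoxychroman-3-ol | CO[C@@H]1c2c(OCc3ccccc3)cc(OCc3ccccc3)cc2O[C@H](c2ccc(OCc3ccccc3)c(OCc3ccccc3)c2)[C@H]1O
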